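**Retrosynthetic overview** (cyclodeca[b]furan labels: C2 lactone C=O, C3 =CH2, C3a/C11a ring fusion, C4 CHOH, C5 C=O, C6 CHMe, C10 C(OH)Me, C11 CH–O–acyl; target = 3aS,4S,6S,10R,11S,11aR)
1. Last step: one intramolecular indium Barbier allylation of a 3-(bromomethyl)butenolide onto an α-keto aldehyde makes the C3a–C4 bond, the C4 carbinol, the exocyclic methylene and the ten-membered ring.
2. The keto aldehyde comes from a terminal 1,2-diol (bis-silyl protected until the end); the butenolide comes from ring-closing metathesis of a 2-(bromomethyl)acrylate of the C11a allylic alcohol.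
3. C11 and C11a come from a Brown (Z)-γ-alkoxyallylboration of an (E)-2-methyl enal; C10 comes from hydroxyl-directed epoxidation and hydride opening; the side-chain ester goes on C11–OH before the lactone is built.
4. The enal and the C6 methyl stereocentre come from (S)-citronellal by proline-catalysed α-oxygenation and SeO2 allylic oxidation.
5. Ring order: five-membered lactone first (step 10), ten-membered carbocycle last (step 13).

Assumption: the four carbon building blocks (the side-chain acid as the pure E isomer) and (−)-Ipc2BOMe are bought.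

**Step 1**
Reactants: 1 (S)-citronellal [(3S)-3,7-dimethyloct-6-enal]
Product: 4 (2R,3S)-3,7-dimethyloct-6-ene-1,2-diol, via anilinooxy aldehyde 2 (not isolated), via anilinooxy alcohol 3 (not isolated)
Conditions: PhNO, (S)-proline (20 mol %), CHCl3, 4 °C; then NaBH4, MeOH, 0 °C; then Zn dust, AcOH, rt
Reagents that add atoms: nitrosobenzene, O=Nc1ccccc1
Why: Proline-catalysed enamine α-aminoxylation puts the future C5 oxygen next to the aldehyde (the 2R centre is set by the catalyst and is only a placeholder that is oxidised later), borohydride reduction prevents epimerisation, zinc cleaves the N–O bond, and the C6 methyl stereocentre is carried over unchanged from citronellal.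

**Step 2**
Reactants: 4 (2R,3S)-3,7-dimethyloct-6-ene-1,2-diol
Product: 5 (2R,3S)-1,2-bis[(tert-butyldimethylsilyl)oxy]-3,7-dimethyloct-6-ene
Conditions: TBSOTf (2.5 equiv), 2,6-lutidine, CH2Cl2, 0 °C
Reagents that add atoms: tert-butyldimethylsilyl trifluoromethanesulfonate, CC(C)(C)[Si](C)(C)OS(=O)(=O)C(F)(F)F
Why: Silyl ether protection of both hydroxyls gives a masked keto aldehyde that tolerates organolithium-derived boranes, LiAlH4, acylations and metathesis and is removed by HF at the end.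

**Step 3**
Reactants: 5 (2R,3S)-1,2-bis[(tert-butyldimethylsilyl)oxy]-3,7-dimethyloct-6-ene
Product: 7 (2E,6S,7R)-7,8-bis[(tert-butyldimethylsilyl)oxy]-2,6-dimethyloct-2-enal, via allylic alcohol 6 (not isolated)
Conditions: SeO2 (cat.), t-BuOOH, salicylic acid (cat.), CH2Cl2, rt; filter; then MnO2, CH2Cl2, rt
Reagents that add atoms: tert-butyl hydroperoxide, CC(C)(C)OO; selenium dioxide, O=[Se]=O
Why: Riley allylic oxidation (ene reaction then 2,3-sigmatropic shift) hydroxylates only the (E)-methyl of the trisubstituted alkene, and MnO2 converges the alcohol/aldehyde mixture to the (E)-enal whose carbonyl carbon becomes C11.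

**Step 4**
Reactants: 7 (2E,6S,7R)-7,8-bis[(tert-butyldimethylsilyl)oxy]-2,6-dimethyloct-2-enal; 8 allyl methoxymethyl ether [3-(methoxymethoxy)prop-1-ene]
Product: 11 (3R,4R,5E,9S,10R)-10,11-bis[(tert-butyldimethylsilyl)oxy]-3-(methoxymethoxy)-5,9-dimethylundeca-1,5-dien-4-ol, via allyllithium 9 (not isolated), via allylborane 10 (not isolated)
Conditions: 8, s-BuLi, THF, −78 °C; (−)-Ipc2BOMe [from (+)-α-pinene]; BF3·OEt2; then 7, −78 °C; then NaOH, H2O2, 0 °C to rt
Reagents that add atoms: none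
Why: Brown (Z)-γ-alkoxyallylboration through a chair Zimmerman–Traxler transition state gives the syn 3,4-diol monoether, and the isopinocampheyl groups choose the aldehyde face, so C11 and C11a are both set by the reagent with their target geometry.

**Step 5**
Reactants: 11 (3R,4R,5E,9S,10R)-10,11-bis[(tert-butyldimethylsilyl)oxy]-3-(methoxymethoxy)-5,9-dimethylundeca-1,5-dien-4-ol
Product: 12 (1S,2R)-1-[(2S,3S)-3-[(3S,4R)-4,5-bis[(tert-butyldimethylsilyl)oxy]-3-methylpentyl]-2-methyloxiran-2-yl]-2-(methoxymethoxy)but-3-en-1-ol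
Conditions: VO(acac)2 (5 mol %), t-BuOOH, CH2Cl2, 0 °C
Reagents that add atoms: tert-butyl hydroperoxide, CC(C)(C)OO
Why: Hydroxyl-directed VO(acac)2-catalysed epoxidation of the allylic alcohol is governed by allylic 1,2-strain from the 2-methyl group and gives the erythro (anti) epoxy alcohol, which fixes the C10 oxygen relative to C11 while the monosubstituted vinyl group is left alone.

**Step 6**
Reactants: 12 (the erythro epoxy alcohol)
Product: 13 (3R,4S,5R,9S,10R)-10,11-bis[(tert-butyldimethylsilyl)oxy]-3-(methoxymethoxy)-5,9-dimethylundec-1-ene-4,5-diol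
Conditions: LiAlH4, THF, 0 °C to rt; H2O, aq. NaOH work-up
Reagents that add atoms: none
Why: Hydride opens the 2,3-epoxy alcohol by SN2 attack at the less substituted carbon (future C9), so the C10–O bond is untouched and the tertiary alcohol keeps the configuration set in step 5.

**Step 7**
Reactants: 13 (the 4,5-diol); 14 (2E)-3-methylpent-2-enoic acid
Product: 15 (3R,4S,5R,9S,10R)-10,11-bis[(tert-butyldimethylsilyl)oxy]-5-hydroxy-3-(methoxymethoxy)-5,9-dimethylundec-1-en-4-yl (2E)-3-methylpent-2-enoate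
Conditions: iPrN=C=NiPr, DMAP, CH2Cl2, rt
Reagents that add atoms: none
Why: Steglich esterification acylates the only secondary hydroxyl (future C11–OH) because the tertiary C10–OH is too hindered, and carbodiimide activation avoids the ketene pathway that would scramble the (E)-enoate.

**Step 8**
Reactants: 15 (the methoxymethyl-protected ester)
Product: 16 (3R,4S,5R,9S,10R)-10,11-bis[(tert-butyldimethylsilyl)oxy]-3,5-dihydroxy-5,9-dimethylundec-1-en-4-yl (2E)-3-methylpent-2-enoate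
Conditions: ZnBr2, n-PrSH, CH2Cl2, 0 °C, 10 min
Reagents that add atoms: none
Why: Lewis acid and thiol cleave the methoxymethyl acetal in minutes while silyl ethers and esters survive, and the short cold reaction limits acyl migration from C11–O to the freed C11a–OH.

**Step 9**
Reactants: 16 (the allylic alcohol); 17 2-(bromomethyl)acrylic acid
Product: 18 (3R,4S,5R,9S,10R)-3-{[2-(bromomethyl)prop-2-enoyl]oxy}-10,11-bis[(tert-butyldimethylsilyl)oxy]-5-hydroxy-5,9-dimethylundec-1-en-4-yl (2E)-3-methylpent-2-enoate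
Conditions: iPrN=C=NiPr, DMAP (5 mol %), CH2Cl2, 0 °C
Reagents that add atoms: none
Why: Steglich esterification again selects the secondary allylic hydroxyl over the tertiary one and installs all remaining lactone carbons together with the allylic bromide.

**Step 10**
Reactants: 18 (the acrylate diene)
Product: 19 (1S,2R,6S,7R)-1-[(2R)-4-(bromomethyl)-5-oxo-2,5-dihydrofuran-2-yl]-7,8-bis[(tert-butyldimethylsilyl)oxy]-2-hydroxy-2,6-dimethyloctyl (2E)-3-methylpent-2-enoate
Conditions: second-generation Grubbs catalyst RuCl2(=CHPh)(PCy3)(H2IMes) (10 mol %), toluene (5 mM), 80 °C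
Reagents that add atoms: none
Why: Ring-closing metathesis between the acrylate and the vinyl group closes the five-membered butenolide with loss of ethene, the trisubstituted enoate is inert to the catalyst, and the C11a stereocentre is not touched.

**Step 11**
Reactants: 19 (the bis-silyl bromobutenolide)
Product: 20 (1S,2R,6S,7R)-1-[(2R)-4-(bromomethyl)-5-oxo-2,5-dihydrofuran-2-yl]-2,7,8-trihydroxy-2,6-dimethyloctyl (2E)-3-methylpent-2-enoate
Conditions: aq. HF (48 %), MeCN, 0 °C to rt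
Reagents that add atoms: none
Why: Fluoride-driven desilylation in an acidic, amine-free medium frees the terminal diol without displacing the reactive allylic bromide or opening the esters and lactone.

**Step 12**
Reactants: 20 (the terminal 1,2-diol)
Product: 21 (1S,2R,6S)-1-[(2R)-4-(bromomethyl)-5-oxo-2,5-dihydrofuran-2-yl]-2-hydroxy-2,6-dimethyl-7,8-dioxooctyl (2E)-3-methylpent-2-enoate
Conditions: IBX (4 equiv), DMSO/THF, rt; used crude at once
Reagents that add atoms: none
Why: IBX oxidises both carbinols of a 1,2-diol to the 1,2-dicarbonyl without glycol cleavage under neutral conditions, which keeps the enolisable C6 centre intact and leaves the tertiary alcohol untouched.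

**Step 13**
Reactants: 21 (the α-keto aldehyde bromobutenolide)
Product: 23 (3aS,4S,6S,10R,11S,11aR)-4,10-dihydroxy-6,10-dimethyl-3-methylidene-2,5-dioxododecahydrocyclodeca[b]furan-11-yl (2E)-3-methylpent-2-enoate, via allylindium 22 (not isolated)
Conditions: indium powder (3 equiv), THF/H2O (1:1), 2 mM, rt
Reagents that add atoms: none
Why: In this intramolecular Barbier allylation the allylindium attacks the aldehyde (far more electrophilic than the adjacent ketone) through its γ-carbon anti to the C11a substituent, giving the trans lactone at C3a, and a chair six-membered transition state with the acyl group equatorial gives the 4S carbinol while the ten-membered ring closes.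

**Compound list**
1 | (S)-citronellal, (3S)-3,7-dimethyloct-6-enal | O=CC[C@@H](C)CCC=C(C)C | starting material
2 | (2R,3S)-3,7-dimethyl-2-[(phenylamino)oxy]oct-6-enal | O=C[C@H](ONc1ccccc1)[C@@H](C)CCC=C(C)C | intermediate
3 | (2R,3S)-3,7-dimethyl-2-[(phenylamino)oxy]oct-6-en-1-ol | OC[C@H](ONc1ccccc1)[C@@H](C)CCC=C(C)C | intermediate
4 | (2R,3S)-3,7-dimethyloct-6-ene-1,2-diol | OC[C@H](O)[C@@H](C)CCC=C(C)C | intermediate
5 | (2R,3S)-1,2-bis[(tert-butyldimethylsilyl)oxy]-3,7-dimethyloct-6-ene | CC(C)(C)[Si](C)(C)OC[C@H](O[Si](C)(C)C(C)(C)C)[C@@H](C)CCC=C(C)C | intermediate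
6 | (2E,6S,7R)-7,8-bis[(tert-butyldimethylsilyl)oxy]-2,6-dimethyloct-2-en-1-ol | CC(C)(C)[Si](C)(C)OC[C@H](O[Si](C)(C)C(C)(C)C)[C@@H](C)CC/C=C(\C)CO | intermediate
7 | (2E,6S,7R)-7,8-bis[(tert-butyldimethylsilyl)oxy]-2,6-dimethyloct-2-enal | CC(C)(C)[Si](C)(C)OC[C@H](O[Si](C)(C)C(C)(C)C)[C@@H](C)CC/C=C(\C)C=O | intermediate
8 | allyl methoxymethyl ether, 3-(methoxymethoxy)prop-1-ene | C=CCOCOC | starting material
9 | [(Z)-3-(methoxymethoxy)allyl]lithium | [Li]C/C=C\OCOC | intermediate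
10 | [(Z)-3-(methoxymethoxy)allyl]bis(isopinocampheyl)borane, isopinocampheyl groups from (+)-α-pinene | COCO/C=C\CB([C@@H]1C[C@@H]2C[C@H]([C@H]1C)C2(C)C)[C@@H]1C[C@@H]2C[C@H]([C@H]1C)C2(C)C | intermediate
11 | (3R,4R,5E,9S,10R)-10,11-bis[(tert-butyldimethylsilyl)oxy]-3-(methoxymethoxy)-5,9-dimethylundeca-1,5-dien-4-ol | CC(C)(C)[Si](C)(C)OC[C@H](O[Si](C)(C)C(C)(C)C)[C@@H](C)CC/C=C(\C)[C@@H](O)[C@H](OCOC)C=C | intermediate
12 | (1S,2R)-1-[(2S,3S)-3-[(3S,4R)-4,5-bis[(tert-butyldimethylsilyl)oxy]-3-methylpentyl]-2-methyloxiran-2-yl]-2-(methoxymethoxy)but-3-en-1-ol | CC(C)(C)[Si](C)(C)OC[C@H](O[Si](C)(C)C(C)(C)C)[C@@H](C)CC[C@@H]1O[C@@]1(C)[C@@H](O)[C@H](OCOC)C=C | intermediate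
13 | (3R,4S,5R,9S,10R)-10,11-bis[(tert-butyldimethylsilyl)oxy]-3-(methoxymethoxy)-5,9-dimethylundec-1-ene-4,5-diol | CC(C)(C)[Si](C)(C)OC[C@H](O[Si](C)(C)C(C)(C)C)[C@@H](C)CCC[C@@](C)(O)[C@@H](O)[C@H](OCOC)C=C | intermediate
14 | (2E)-3-methylpent-2-enoic acid | CC/C(C)=C/C(=O)O | starting material
15 | (3R,4S,5R,9S,10R)-10,11-bis[(tert-butyldimethylsilyl)oxy]-5-hydroxy-3-(methoxymethoxy)-5,9-dimethylundec-1-en-4-yl (2E)-3-methylpent-2-enoate | CC(C)(C)[Si](C)(C)OC[C@H](O[Si](C)(C)C(C)(C)C)[C@@H](C)CCC[C@@](C)(O)[C@@H](OC(=O)/C=C(\C)CC)[C@H](OCOC)C=C | intermediate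
16 | (3R,4S,5R,9S,10R)-10,11-bis[(tert-butyldimethylsilyl)oxy]-3,5-dihydroxy-5,9-dimethylundec-1-en-4-yl (2E)-3-methylpent-2-enoate | CC(C)(C)[Si](C)(C)OC[C@H](O[Si](C)(C)C(C)(C)C)[C@@H](C)CCC[C@@](C)(O)[C@@H](OC(=O)/C=C(\C)CC)[C@H](O)C=C | intermediate
17 | 2-(bromomethyl)acrylic acid | C=C(CBr)C(=O)O | starting material
18 | (3R,4S,5R,9S,10R)-3-{[2-(bromomethyl)prop-2-enoyl]oxy}-10,11-bis[(tert-butyldimethylsilyl)oxy]-5-hydroxy-5,9-dimethylundec-1-en-4-yl (2E)-3-methylpent-2-enoate | CC(C)(C)[Si](C)(C)OC[C@H](O[Si](C)(C)C(C)(C)C)[C@@H](C)CCC[C@@](C)(O)[C@@H](OC(=O)/C=C(\C)CC)[C@H](OC(=O)C(=C)CBr)C=C | intermediate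
19 | (1S,2R,6S,7R)-1-[(2R)-4-(bromomethyl)-5-oxo-2,5-dihydrofuran-2-yl]-7,8-bis[(tert-butyldimethylsilyl)oxy]-2-hydroxy-2,6-dimethyloctyl (2E)-3-methylpent-2-enoate | CC(C)(C)[Si](C)(C)OC[C@H](O[Si](C)(C)C(C)(C)C)[C@@H](C)CCC[C@@](C)(O)[C@@H](OC(=O)/C=C(\C)CC)[C@@H]1OC(=O)C(CBr)=C1 | intermediate
20 | (1S,2R,6S,7R)-1-[(2R)-4-(bromomethyl)-5-oxo-2,5-dihydrofuran-2-yl]-2,7,8-trihydroxy-2,6-dimethyloctyl (2E)-3-methylpent-2-enoate | OC[C@H](O)[C@@H](C)CCC[C@@](C)(O)[C@@H](OC(=O)/C=C(\C)CC)[C@@H]1OC(=O)C(CBr)=C1 | intermediate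
21 | (1S,2R,6S)-1-[(2R)-4-(bromomethyl)-5-oxo-2,5-dihydrofuran-2-yl]-2-hydroxy-2,6-dimethyl-7,8-dioxooctyl (2E)-3-methylpent-2-enoate | O=CC(=O)[C@@H](C)CCC[C@@](C)(O)[C@@H](OC(=O)/C=C(\C)CC)[C@@H]1OC(=O)C(CBr)=C1 | intermediate
22 | allylindium dibromide (RInBr2) formed from 21 at the CH2Br carbon | O=CC(=O)[C@@H](C)CCC[C@@](C)(O)[C@@H](OC(=O)/C=C(\C)CC)[C@@H]1OC(=O)C(C[In](Br)Br)=C1 | intermediate
23 | (3aS,4S,6S,10R,11S,11aR)-4,10-dihydroxy-6,10-dimethyl-3-methylidene-2,5-dioxododecahydrocyclodeca[b]furan-11-yl (2E)-3-methylpent-2-enoate (CNP0197047.1) | C=C1C(=O)O[C@@H]2[C@@H]1[C@H](O)C(=O)[C@@H](C)CCC[C@@](C)(O)[C@H]2OC(=O)/C=C(\C)CC | target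

**Totals**
Total steps: 13. Longest linear sequence: 13 steps, from 1 to 23; compounds 8, 14 and 17 are bought and enter directly.

**Three steps most likely to fail**

Step 13, the macrocyclic Barbier reaction on the keto aldehyde. Risks are oligomerisation, the wrong C4 epimer, and loss of the C6 configuration in the 1,2-dicarbonyl. The fallback closes the ring before the C5 ketone exists; it sets out from 19 and comes back at 23. Cold aq. HF in MeCN removes only the primary silyl group to give the primary alcohol F1, and Dess–Martin periodinane gives the α-silyloxy aldehyde F2. Indium in THF/H2O then closes the ring on this robust mono-aldehyde to the macrocyclic 5-silyl ether F3. Allyl chloroformate and pyridine mask the new C4 hydroxyl as the allyl carbonate F4, aq. HF in MeCN frees the C5 alcohol F5, and Dess–Martin periodinane gives the C5 ketone F6. Pd(PPh3)4 with PhSiH3 removes the allyl carbonate and gives 23.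

Step 12, the double oxidation of the free glycol. Risks are C–C cleavage and attack of DMSO on the allylic bromide. The fallback oxidises stepwise so that no free glycol meets the oxidant; it sets out from 20 and comes back at 21. TBSOTf (1 equiv) and 2,6-lutidine at −78 °C silylate only the primary hydroxyl to give the mono-silyl ether F7. Dess–Martin periodinane oxidises the C5 carbinol to the α-silyloxy ketone F8, aq. HF in MeCN gives the α-hydroxy ketone F9, and Dess–Martin periodinane oxidises the primary ketol to 21.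

Step 10, ring-closing metathesis onto a hindered, electron-poor 2-(bromomethyl)acrylate. The fallback closes the unsubstituted butenolide first and adds the CH2Br carbon afterwards; it sets out from 16 and comes back at 19. Acryloyl chloride and iPr2NEt give the acrylate F10, and second-generation Grubbs catalyst closes the unsubstituted butenolide F11. Morita–Baylis–Hillman hydroxymethylation (aq. CH2O, PBu3 cat., THF) gives the 3-(hydroxymethyl)butenolide F12, and CBr4/PPh3 (Appel reaction) gives 19.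

**Further compounds**
F1 | step 13 | primary alcohol, 7-O-TBS-8-hydroxy analogue of 19 (1S,2R,6S,7R; furanone 2R) | OC[C@H](O[Si](C)(C)C(C)(C)C)[C@@H](C)CCC[C@@](C)(O)[C@@H](OC(=O)/C=C(\C)CC)[C@@H]1OC(=O)C(CBr)=C1
F2 | step 13 | α-silyloxy aldehyde, (7R)-7-O-TBS-8-oxo analogue of 19 | O=C[C@H](O[Si](C)(C)C(C)(C)C)[C@@H](C)CCC[C@@](C)(O)[C@@H](OC(=O)/C=C(\C)CC)[C@@H]1OC(=O)C(CBr)=C1
F3 | step 13 | (3aS,4S,5R,6S,10R,11S,11aR)-5-[(tert-butyldimethylsilyl)oxy]-4,10-dihydroxy-6,10-dimethyl-3-methylidene-2-oxododecahydrocyclodeca[b]furan-11-yl (2E)-3-methylpent-2-enoate | C=C1C(=O)O[C@@H]2[C@@H]1[C@H](O)[C@H](O[Si](C)(C)C(C)(C)C)[C@@H](C)CCC[C@@](C)(O)[C@H]2OC(=O)/C=C(\C)CC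
F4 | step 13 | C4 allyl carbonate of F3 (all stereocentres as in F3) | C=C1C(=O)O[C@@H]2[C@@H]1[C@H](OC(=O)OCC=C)[C@H](O[Si](C)(C)C(C)(C)C)[C@@H](C)CCC[C@@](C)(O)[C@H]2OC(=O)/C=C(\C)CC
F5 | step 13 | C5 alcohol, desilylated F4 (all stereocentres as in F3) | C=C1C(=O)O[C@@H]2[C@@H]1[C@H](OC(=O)OCC=C)[C@H](O)[C@@H](C)CCC[C@@](C)(O)[C@H]2OC(=O)/C=C(\C)CC
F6 | step 13 | C5 ketone, the C4 allyl carbonate of 23 (stereocentres as in 23) | C=C1C(=O)O[C@@H]2[C@@H]1[C@H](OC(=O)OCC=C)C(=O)[C@@H](C)CCC[C@@](C)(O)[C@H]2OC(=O)/C=C(\C)CC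
F7 | step 12 | mono-silyl ether, 8-O-TBS derivative of 20 (1S,2R,6S,7R; furanone 2R) | CC(C)(C)[Si](C)(C)OC[C@H](O)[C@@H](C)CCC[C@@](C)(O)[C@@H](OC(=O)/C=C(\C)CC)[C@@H]1OC(=O)C(CBr)=C1
F8 | step 12 | α-silyloxy ketone, 7-oxo-8-O-TBS analogue of 20 (1S,2R,6S; furanone 2R) | CC(C)(C)[Si](C)(C)OCC(=O)[C@@H](C)CCC[C@@](C)(O)[C@@H](OC(=O)/C=C(\C)CC)[C@@H]1OC(=O)C(CBr)=C1
F9 | step 12 | α-hydroxy ketone, 7-oxo-8-hydroxy analogue of 20 (1S,2R,6S; furanone 2R) | OCC(=O)[C@@H](C)CCC[C@@](C)(O)[C@@H](OC(=O)/C=C(\C)CC)[C@@H]1OC(=O)C(CBr)=C1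
F10 | step 10 | acrylate, 3-O-acryloyl derivative of 16 (3R,4S,5R,9S,10R) | CC(C)(C)[Si](C)(C)OC[C@H](O[Si](C)(C)C(C)(C)C)[C@@H](C)CCC[C@@](C)(O)[C@@H](OC(=O)/C=C(\C)CC)[C@H](OC(=O)C=C)C=C
F11 | step 10 | unsubstituted butenolide, analogue of 19 lacking the CH2Br group (1S,2R,6S,7R; furanone 2R) | CC(C)(C)[Si](C)(C)OC[C@H](O[Si](C)(C)C(C)(C)C)[C@@H](C)CCC[C@@](C)(O)[C@@H](OC(=O)/C=C(\C)CC)[C@@H]1OC(=O)C=C1
F12 | step 10 | 3-(hydroxymethyl)butenolide, analogue of 19 with CH2OH in place of CH2Br | CC(C)(C)[Si](C)(C)OC[C@H](O[Si](C)(C)C(C)(C)C)[C@@H](C)CCC[C@@](C)(O)[C@@H](OC(=O)/C=C(\C)CC)[C@@H]1OC(=O)C(CO)=C1
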